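**Retrosynthetic overview** (text numbering: ring A = C2–C6 with the carbinol C3; nine-membered ring B = C1, C2, C6, C7, C8, C9, C10, C11, C12; ring C = C10–C14 with C13=O)
- Ring B is opened last-first at C8–C9: intramolecular vinylogous Mukaiyama aldol of the ring C silyl dienol ether onto a C8 aldehyde.
- Ring A is cut at C4–C5 and C2–C3 in one operation: an acyclic C2 alkenyl boronate carrying a CH2I group (C5) on C6 is annulated with 2-lithio-3-methoxypropene (C3, C4, CH2OMe); boron ends on C3 and is oxidised to the C3 hydroxyl.
- Enabling feature: in ring A the oxygenated quaternary C3 sits between the alkene carbon C2 and the C4–C5 ethano link to C6, which is exactly the array produced when an alkenyl group shifts from boron to carbon while a C5 radical attacks the other alkene carbon.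
- C1–C12 is cut next: an alkynyl Grignard fragment (C1, C2, C5–C8, from furan-2(5H)-one) adds to a ring C ene-dione; syn protoboration then fixes the alkene geometry and places boron on C2.
- Ring order: ring C (preformed), ring A (key step), ring B (last).

Key step: step 17

Assumption: the facial sense of the reagent-controlled step 1 is taken from the usual model; if the opposite sense were required, the antipodal ligand would be used with no other change. In step 11, whichever oxaziridine enantiomer delivers the drawn configuration is meant.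

Step 1
Reactants: 1 furan-2(5H)-one; 2 potassium vinyltrifluoroborate
Product: 3 (S)-4-vinyldihydrofuran-2(3H)-one
Conditions: [Rh(cod)2]PF6 (3 mol%), (S)-BINAP, toluene/H2O, 100 °C
Reagents that add atoms: none
Why: Rhodium-catalysed asymmetric conjugate addition of the vinylborate to the butenolide, in which the chiral diphosphine differentiates the faces of the planar lactone and should set C6 as 4S, the sense expected from the model for cyclic enones and unsaturated lactones.

Step 2
Reactants: 3 (S)-4-vinyldihydrofuran-2(3H)-one
Product: 5 (3R,4R)-3-methyl-4-vinyldihydrofuran-2(3H)-one, via lithium enolate 4 (not isolated)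
Conditions: LiN(iPr)2, THF, −78 °C; MeI, −78 → −40 °C
Reagents that add atoms: iodomethane, CI
Why: Enolate alkylation of a 4-substituted γ-butyrolactone, where the electrophile approaches the face opposite the vinyl group and so sets C7 trans to C6.

Step 3
Reactants: 5 (3R,4R)-3-methyl-4-vinyldihydrofuran-2(3H)-one
Product: 7 (3R,4R)-4-methyl-5-oxotetrahydrofuran-3-carbaldehyde, via secondary ozonide 6 (not isolated)
Conditions: O3, CH2Cl2/MeOH, −78 °C; PPh3, −78 °C → rt
Reagents that add atoms: ozone, [O-][O+]=O
Why: Ozonolysis with reductive work-up cleaves the only alkene to the aldehyde, and C6 (now α to the aldehyde) stays trans to C7 because that is the more stable arrangement on the lactone.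

Step 4
Reactants: 7 (3R,4R)-4-methyl-5-oxotetrahydrofuran-3-carbaldehyde
Product: 8 (3R,4S)-4-ethynyl-3-methyldihydrofuran-2(3H)-one
Conditions: dimethyl (1-diazo-2-oxopropyl)phosphonate, K2CO3, MeOH, 0 °C → rt
Reagents that add atoms: dimethyl (1-diazo-2-oxopropyl)phosphonate, COP(=O)(OC)C(=[N+]=[N-])C(C)=O
Why: Seyferth–Gilbert homologation (Ohira–Bestmann variant) converts the aldehyde into the terminal alkyne under carbonate conditions that can at most equilibrate C6 to the trans lactone already present.

Step 5
Reactants: 8 (3R,4S)-4-ethynyl-3-methyldihydrofuran-2(3H)-one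
Product: 9 (3R,4S)-4-ethynyl-3-methyltetrahydrofuran-2-ol (lactol, both anomers)
Conditions: iBu2AlH, CH2Cl2, −78 °C
Reagents that add atoms: none
Why: Low-temperature hydride reduction of a γ-lactone stops at the lactol, which keeps the two oxygenated termini (C5 and C8) differentiated.

Step 6
Reactants: 9 (3R,4S)-4-ethynyl-3-methyltetrahydrofuran-2-ol
Product: 11 (2S,3R)-3-cyano-2-ethynylbutyl methanesulfonate, via hydroxy oxime 10 (not isolated)
Conditions: NH2OH·HCl, pyridine, EtOH, rt; evaporate; MsCl, Et3N, CH2Cl2, 0 °C → rt
Reagents that add atoms: hydroxylamine hydrochloride, [NH3+]O.[Cl-]; methanesulfonyl chloride, CS(=O)(=O)Cl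
Why: Oxime formation opens the lactol and sulfonylation of both hydroxyls followed by base-induced loss of methanesulfonate from the oxime (aldoxime dehydration) gives the nitrile and the primary mesylate, so that C8 is carried as a latent aldehyde inert to organometallic reagents at low temperature.

Step 7
Reactants: 12 3-methylbutanal; 13 3-methylbut-3-en-2-one
Product: 14 3,7-dimethyloctane-2,5-dione (racemic)
Conditions: 3-benzyl-5-(2-hydroxyethyl)-4-methylthiazolium chloride (10 mol%), Et3N, EtOH, 80 °C
Reagents that add atoms: none
Why: Stetter reaction, in which the thiazolium-derived acyl anion equivalent of the aldehyde adds in conjugate fashion to the vinyl ketone to give the 1,4-diketone.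

Step 8
Reactants: 14 3,7-dimethyloctane-2,5-dione
Product: 15 2-isopropyl-3,4-dimethylcyclopent-2-en-1-one (racemic)
Conditions: NaOH, H2O/EtOH, reflux
Reagents that add atoms: none
Why: Intramolecular aldol condensation of the 1,4-diketone under equilibrating base, which funnels to the tetrasubstituted cyclopentenone as in classical jasmone-type cyclisations.

Step 9
Reactants: 15 2-isopropyl-3,4-dimethylcyclopent-2-en-1-one
Product: 17 5-hydroxy-2-isopropyl-3,4-dimethylcyclopent-2-en-1-one (diastereomer mixture), via lithium enolate 16 (not isolated)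
Conditions: LiN(iPr)2, THF, −78 °C; 3-phenyl-2-(phenylsulfonyl)oxaziridine, −78 °C
Reagents that add atoms: 3-phenyl-2-(phenylsulfonyl)oxaziridine, O=S(=O)(N1OC1c1ccccc1)c1ccccc1
Why: Kinetic deprotonation occurs at the α′ methylene (the future C12) and oxygen transfer from the N-sulfonyloxaziridine gives the acyloin, whose configuration is irrelevant because the carbon is oxidised in step 10.

Step 10
Reactants: 17 5-hydroxy-2-isopropyl-3,4-dimethylcyclopent-2-en-1-one
Product: 18 3-isopropyl-4,5-dimethylcyclopent-3-ene-1,2-dione
Conditions: Dess–Martin periodinane, NaHCO3, CH2Cl2, 0 °C → rt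
Reagents that add atoms: none
Why: Dess–Martin oxidation of the secondary acyloin to the 1,2-dione under buffered conditions.

Step 11
Reactants: 18 3-isopropyl-4,5-dimethylcyclopent-3-ene-1,2-dione
Product: 20 (R)-5-hydroxy-3-isopropyl-4,5-dimethylcyclopent-3-ene-1,2-dione, via potassium dienolate 19 (not isolated)
Conditions: KN(SiMe3)2, THF, −78 °C; (camphorsulfonyl)oxaziridine (enantiomer that gives 20), −78 °C
Reagents that add atoms: (camphorsulfonyl)oxaziridine (one enantiomer written without stereodescriptors), CC1(C)C2CCC13CS(=O)(=O)N4OC34C2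
Why: Reagent-controlled asymmetric hydroxylation of a prochiral enolate with a chiral N-sulfonyloxaziridine, in which the delocalised dienolate should be attacked at its less hindered methyl-bearing terminus (C11) and the camphor-derived reagent selects the face that gives the 5R carbinol.

Step 12
Reactants: 11 (2S,3R)-3-cyano-2-ethynylbutyl methanesulfonate; 20 (R)-5-hydroxy-3-isopropyl-4,5-dimethylcyclopent-3-ene-1,2-dione
Product: 23 (2R,3S)-5-[(1S,5R)-1,5-dihydroxy-3-isopropyl-4,5-dimethyl-2-oxocyclopent-3-en-1-yl]-3-(mesyloxymethyl)-2-methylpent-4-ynenitrile, via alkynylmagnesium chloride 21 (not isolated), via chloromagnesium alkoxide 22 (not isolated)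
Conditions: 11, iPrMgCl·LiCl, THF, 0 °C; 20, tBuMgCl, THF, −78 °C; mix, −78 → −30 °C; aq NH4Cl
Reagents that add atoms: none
Why: 1,2-Addition of an alkynylmagnesium reagent to the non-conjugated ketone of the dione, activated and directed by the neighbouring magnesium alkoxide, whose chelate turns the C11 methyl over one face so that the alkynyl group enters cis to the C11 oxygen and gives the trans-diol with C12 as required (convergent union at the fully substituted C12).

Step 13
Reactants: 23 propargylic diol
Product: 24 Z-alkenyl pinacol boronate (boron on C2, hydrogen on C1, C6 and C12 cis; other centres as in 23)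
Conditions: CuCl (5 mol%), Xantphos (5 mol%), NaOtBu (10 mol%), B2pin2, MeOH, THF, rt
Reagents that add atoms: bis(pinacolato)diboron, CC1(C)OB(OC1(C)C)B1OC(C)(C)C(C)(C)O1
Why: Copper-catalysed syn protoboration (borylcupration then protonation by methanol) of the internal propargylic alcohol, in which boron goes to the alkyne carbon remote from the carbinol for electronic and steric reasons, while the tetrasubstituted enone and the β-branched mesylate should not react.

Step 14
Reactants: 24 Z-alkenyl pinacol boronate
Product: 25 primary iodide (mesylate of 24 replaced by iodide)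
Conditions: NaI, acetone, 55 °C
Reagents that add atoms: sodium iodide, [Na+].[I-]
Why: Finkelstein exchange of the primary mesylate for iodide.

Step 15
Reactants: 25 primary iodide
Product: 26 tris(triethylsilyl) derivative (C11 and C12 triethylsilyl ethers; ring C as the C13 silyl dienol ether with an exocyclic C9 methylene)
Conditions: Et3SiOTf, Et3N, CH2Cl2, −78 → 0 °C
Reagents that add atoms: triethylsilyl trifluoromethanesulfonate, CC[Si](CC)(CC)OS(=O)(=O)C(F)(F)F
Why: Silyl triflate with amine base silylates both tertiary alcohols and converts the enone, whose only γ-hydrogens are on the C9 methyl, into the silyl dienol ether, so that no electrophilic carbonyl or acidic hydroxyl remains for step 17 and the nucleophile for step 19 is already in place.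

Step 16
Reactants: 27 2,3-dibromoprop-1-ene
Product: 28 2-bromo-3-methoxyprop-1-ene
Conditions: NaOMe, MeOH, 0 °C → rt
Reagents that add atoms: sodium methoxide, [Na+].[O-]C
Why: SN2 displacement of the allylic bromide by methoxide, the vinylic bromide being inert.

Step 17
Reactants: 26 tris(triethylsilyl) alkenyl boronate iodide; 28 2-bromo-3-methoxyprop-1-ene
Product: 31 ring A cyclopentyl boronate (C3 bears Bpin and CH2OMe, boron trans to the C7 side chain on C6; E alkene C2=C1; nitrile and silyl groups unchanged), via 2-lithio-3-methoxyprop-1-ene 29 (not isolated), via lithium bis(alkenyl) pinacol borate 30 (not isolated)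
Conditions: 28, tBuLi (2 equiv), Et2O, −78 °C; 26, THF, −78 → 0 °C; NiBr2(dme) (10 mol%), 4,4′-di-tert-butyl-2,2′-bipyridine (12 mol%), THF/DMSO, 25 °C
Reagents that add atoms: none
Why: Proposed new method: addition of alkenyllithium 29 to the boronate of 26 should give borate 30; iodine abstraction by low-valent nickel then gives the C5 radical, which can reach only the CH2 terminus of the new propenyl group (6-endo-trig through boron, since attack on its own alkene would need a three- or four-membered ring) and forms C4–C5 with an α-boryl radical at C3, and one-electron oxidation of that radical triggers the 1,2-shift of the C2 alkenyl group from boron to C3 (C2–C3), contracting the six-membered borate ring to the cyclopentane with boron left on C3. The closest known reaction types are the nickel-catalysed conjunctive cross-coupling of alkenylboron ate complexes with alkyl iodides and the radical-polar crossover of vinyl boronate complexes, both intermolecular three-component couplings; the intramolecular ring-forming variant with an alkenyl migrating group is the proposal. Ring A is therefore closed by a 6-endo radical addition followed by a ring-contracting 1,2-metalate shift, formally a [3+2] annulation of the C5–C6–C2 unit with the two alkene carbons of the reagent. The new stereocentre C3 is controlled by C6: in the bridged transition state boron spans C2 and C3 on one face of the forming ring and the bulky C7 substituent on C6 takes the other, so boron (later OH) should end trans to C7 and CH2OMe cis, as in the target, while the alkenyl group migrates with retention so the geometry set in step 13 becomes the E alkene. The step needs chemoselective borate formation (secured because the ring C ketone is masked as its silyl dienol ether and the nitrile is slow at −78 °C) and radical addition plus migration must outrun reduction of the C5 radical.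

Step 18
Reactants: 31 ring A cyclopentyl boronate
Product: 32 C8 aldehyde (nitrile of 31 converted to CHO)
Conditions: iBu2AlH, toluene, −78 °C; aq potassium sodium tartrate
Reagents that add atoms: water, O
Why: Partial reduction of the nitrile to the N-aluminio imine, hydrolysed on work-up to the aldehyde, with the silyl ethers, silyl dienol ether and tertiary boronate expected to survive at −78 °C.

Step 19
Reactants: 32 C8 aldehyde
Product: 33 tricyclic boronate (ring B closed, 8S hydroxyl, ring C enone restored, C11 and C12 triethylsilyl ethers, C3 Bpin)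
Conditions: BF3·OEt2, CH2Cl2 (high dilution, slow addition), −78 °C; aq NaHCO3
Reagents that add atoms: none
Why: Intramolecular vinylogous Mukaiyama aldol reaction in which the Lewis-acid-activated aldehyde is attacked by the exocyclic γ-carbon C9 of the silyl dienol ether, closing the nine-membered ring B (9-exo-trig at the aldehyde) and regenerating the enone, with C8 set by the cyclic transition state, in which the tether reaches C9 from the ring C face carrying the C12 side chain and the C7 methyl is expected to sit pseudo-equatorial to give the 8S alcohol.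

Step 20
Reactants: 33 tricyclic boronate
Product: 34 11,12-bis-O-triethylsilyl brassicicene M
Conditions: NaBO3·4H2O, THF/H2O, rt
Reagents that add atoms: sodium perborate, [Na+].[O-]OB=O
Why: Perborate oxidation of the tertiary boronate proceeds by 1,2-migration of C3 from boron to oxygen with retention, so the C3 configuration from step 17 becomes that of the tertiary alcohol.

Step 21
Reactants: 34 11,12-bis-O-triethylsilyl brassicicene M
Product: 35 brassicicene M
Conditions: HF·pyridine, pyridine, THF, 0 °C → rt
Reagents that add atoms: none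
Why: Buffered fluoride cleavage of the two tertiary triethylsilyl ethers, under conditions that should leave the tertiary allylic alcohol and the δ-hydroxy enone intact.

**Compound list**
1 | furan-2(5H)-one | O=C1OCC=C1 | starting material
2 | potassium vinyltrifluoroborate | [K+].C=C[B-](F)(F)F | starting material
3 | (S)-4-vinyldihydrofuran-2(3H)-one | O=C1OC[C@H](C=C)C1 | intermediate
4 | lithium enolate of 3 | [Li]OC1=C[C@@H](C=C)CO1 | intermediate
5 | (3R,4R)-3-methyl-4-vinyldihydrofuran-2(3H)-one | O=C1OC[C@H](C=C)[C@H]1C | intermediate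
6 | secondary ozonide (1,2,4-trioxolane) of 5 | O=C1OC[C@H](C2OCOO2)[C@H]1C | intermediate
7 | (3R,4R)-4-methyl-5-oxotetrahydrofuran-3-carbaldehyde | O=C1OC[C@H](C=O)[C@H]1C | intermediate
8 | (3R,4S)-4-ethynyl-3-methyldihydrofuran-2(3H)-one | O=C1OC[C@H](C#C)[C@H]1C | intermediate
9 | (3R,4S)-4-ethynyl-3-methyltetrahydrofuran-2-ol (anomers) | OC1OC[C@H](C#C)[C@H]1C | intermediate
10 | (2R,3S)-3-(hydroxymethyl)-2-methylpent-4-ynal oxime | ON=C[C@H](C)[C@H](CO)C#C | intermediate
11 | (2S,3R)-3-cyano-2-ethynylbutyl methanesulfonate | CS(=O)(=O)OC[C@H](C#C)[C@@H](C)C#N | intermediate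
12 | 3-methylbutanal | CC(C)CC=O | starting material
13 | 3-methylbut-3-en-2-one | CC(=O)C(C)=C | starting material
14 | 3,7-dimethyloctane-2,5-dione (racemic) | CC(=O)C(C)CC(=O)CC(C)C | intermediate
15 | 2-isopropyl-3,4-dimethylcyclopent-2-en-1-one (racemic) | CC(C)C1=C(C)C(C)CC1=O | intermediate
16 | lithium cross-conjugated enolate of 15 | CC(C)C1=C(C)C(C)C=C1O[Li] | intermediate
17 | 5-hydroxy-2-isopropyl-3,4-dimethylcyclopent-2-en-1-one (diastereomers) | CC(C)C1=C(C)C(C)C(O)C1=O | intermediate
18 | 3-isopropyl-4,5-dimethylcyclopent-3-ene-1,2-dione | CC(C)C1=C(C)C(C)C(=O)C1=O | intermediate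
19 | potassium dienolate of 18 | CC(C)C1=C(C)C(C)=C(O[K])C1=O | intermediate
20 | (R)-5-hydroxy-3-isopropyl-4,5-dimethylcyclopent-3-ene-1,2-dione | CC(C)C1=C(C)[C@@](C)(O)C(=O)C1=O | intermediate
21 | alkynylmagnesium chloride of 11 | CS(=O)(=O)OC[C@H](C#C[Mg]Cl)[C@@H](C)C#N | intermediate
22 | chloromagnesium alkoxide of 20 | CC(C)C1=C(C)[C@@](C)(O[Mg]Cl)C(=O)C1=O | intermediate
23 | (2R,3S)-5-[(1S,5R)-1,5-dihydroxy-3-isopropyl-4,5-dimethyl-2-oxocyclopent-3-en-1-yl]-3-(mesyloxymethyl)-2-methylpent-4-ynenitrile | CS(=O)(=O)OC[C@@H]([C@@H](C)C#N)C#C[C@@]1(O)C(=O)C(C(C)C)=C(C)[C@@]1(C)O | intermediate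
24 | Z-alkenyl pinacol boronate from 23 (B on C2; C6 and C12 cis) | CS(=O)(=O)OC[C@@H]([C@@H](C)C#N)/C(B2OC(C)(C)C(C)(C)O2)=C\[C@@]1(O)C(=O)C(C(C)C)=C(C)[C@@]1(C)O | intermediate
25 | primary iodide corresponding to 24 | IC[C@@H]([C@@H](C)C#N)/C(B2OC(C)(C)C(C)(C)O2)=C\[C@@]1(O)C(=O)C(C(C)C)=C(C)[C@@]1(C)O | intermediate
26 | tris(triethylsilyl) derivative of 25 (C11-O, C12-O silyl ethers; C13 silyl dienol ether, exocyclic C9 methylene) | IC[C@@H]([C@@H](C)C#N)/C(B2OC(C)(C)C(C)(C)O2)=C\[C@@]1(O[Si](CC)(CC)CC)C(O[Si](CC)(CC)CC)=C(C(C)C)C(=C)[C@@]1(C)O[Si](CC)(CC)CC | intermediate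
27 | 2,3-dibromoprop-1-ene | BrCC(Br)=C | starting material
28 | 2-bromo-3-methoxyprop-1-ene | COCC(Br)=C | intermediate
29 | 2-lithio-3-methoxyprop-1-ene | [Li]C(=C)COC | intermediate
30 | lithium bis(alkenyl) pinacol borate from 26 and 29 | [Li+].IC[C@@H]([C@@H](C)C#N)/C([B-]2(C(=C)COC)OC(C)(C)C(C)(C)O2)=C\[C@@]1(O[Si](CC)(CC)CC)C(O[Si](CC)(CC)CC)=C(C(C)C)C(=C)[C@@]1(C)O[Si](CC)(CC)CC | intermediate
31 | ring A cyclopentyl boronate (C3: Bpin trans to the C7 chain, CH2OMe cis; E alkene; C8 nitrile) | COC[C@@]1(B3OC(C)(C)C(C)(C)O3)CC[C@@H]([C@@H](C)C#N)/C1=C\[C@@]1(O[Si](CC)(CC)CC)C(O[Si](CC)(CC)CC)=C(C(C)C)C(=C)[C@@]1(C)O[Si](CC)(CC)CC | intermediate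
32 | C8 aldehyde corresponding to 31 | COC[C@@]1(B3OC(C)(C)C(C)(C)O3)CC[C@@H]([C@@H](C)C=O)/C1=C\[C@@]1(O[Si](CC)(CC)CC)C(O[Si](CC)(CC)CC)=C(C(C)C)C(=C)[C@@]1(C)O[Si](CC)(CC)CC | intermediate
33 | tricyclic C3 boronate (ring B closed, 8S-OH, enone, 11,12-bis-O-triethylsilyl) | COC[C@@]1(B3OC(C)(C)C(C)(C)O3)CC[C@@H]2/C1=C\[C@@]1(O[Si](CC)(CC)CC)C(=O)C(C(C)C)=C(C[C@H](O)[C@@H]2C)[C@@]1(C)O[Si](CC)(CC)CC | intermediate
34 | 11,12-bis-O-triethylsilyl brassicicene M | COC[C@@]1(O)CC[C@@H]2/C1=C\[C@@]1(O[Si](CC)(CC)CC)C(=O)C(C(C)C)=C(C[C@H](O)[C@@H]2C)[C@@]1(C)O[Si](CC)(CC)CC | intermediate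
35 | brassicicene M | COC[C@@]1(O)CC[C@@H]2/C1=C\[C@@]1(O)C(=O)C(C(C)C)=C(C[C@H](O)[C@@H]2C)[C@@]1(C)O | target

**Totals**
Total step count: 21. Longest linear sequence: 15 steps (steps 1–6, 12–15, 17–21).

**Three steps most likely to fail**

1. Step 17. The C5 radical may be reduced, or may couple at nickel, before it adds to the borate alkene; facial control at C3 during the ring contraction may also be poor. Fallback with known reactions: starting from iodide 25, C-alkylation of methyl 4-methoxy-3-oxobutanoate (K2CO3, DMF) would give the β-keto ester F1. Ester hydrolysis and decarboxylation (LiOH, THF/H2O, then pH 5) would give the methoxymethyl ketone F2. Rhodium-catalysed intramolecular 1,2-addition of the alkenyl boronate to the ketone ([Rh(cod)OH]2, dioxane/H2O) would close ring A to the tertiary alcohol F3. Persilylation as in step 15 would give the tetrakis(triethylsilyl) compound F4, nitrile reduction as in step 18 the aldehyde F5, ring closure as in step 19 the tricycle F6, and desilylation as in step 21 would return to the route at 35.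

2. Step 19. The nine-membered ring closure may be slow enough for intermolecular aldol addition and desilylation to compete, and facial selectivity at the C8 aldehyde may be poor (the open-chain preference would favour the 7,8-syn alcohol rather than the required anti one). Fallback: starting from 33 obtained as a mixture of C8 epimers, oxidation with Dess–Martin periodinane would give the C8 ketone F7; reduction from the exposed face of the rigid bicycle (NaBH4, MeOH, −78 °C, or a bulky trialkylborohydride) would then set C8 by substrate control and return to 33.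

3. Step 11. Oxygen transfer may occur partly at the isopropyl-bearing terminus of the dienolate, and facial discrimination by the chiral oxaziridine may be low. Fallback: starting from dione 18, hydroxylation with the achiral oxaziridine of step 9 would give the racemic hydroxy dione F8; union with enantiopure 11 as in step 12 and chromatographic separation from the ring C diastereomer F9 (the alkyne fragment acting as resolving partner) would return to the route at 23.

Further compounds
F1 | step 17 | β-keto ester from 25 and methyl 4-methoxy-3-oxobutanoate | COCC(=O)C(C(=O)OC)C[C@@H]([C@@H](C)C#N)/C(B2OC(C)(C)C(C)(C)O2)=C\[C@@]1(O)C(=O)C(C(C)C)=C(C)[C@@]1(C)O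
F2 | step 17 | methoxymethyl ketone | COCC(=O)CC[C@@H]([C@@H](C)C#N)/C(B2OC(C)(C)C(C)(C)O2)=C\[C@@]1(O)C(=O)C(C(C)C)=C(C)[C@@]1(C)O
F3 | step 17 | ring A tertiary alcohol (triol enone nitrile) | COC[C@@]1(O)CC[C@@H]([C@@H](C)C#N)/C1=C\[C@@]1(O)C(=O)C(C(C)C)=C(C)[C@@]1(C)O
F4 | step 17 | tetrakis(triethylsilyl) compound | COC[C@@]1(O[Si](CC)(CC)CC)CC[C@@H]([C@@H](C)C#N)/C1=C\[C@@]1(O[Si](CC)(CC)CC)C(O[Si](CC)(CC)CC)=C(C(C)C)C(=C)[C@@]1(C)O[Si](CC)(CC)CC
F5 | step 17 | C8 aldehyde of F4 | COC[C@@]1(O[Si](CC)(CC)CC)CC[C@@H]([C@@H](C)C=O)/C1=C\[C@@]1(O[Si](CC)(CC)CC)C(O[Si](CC)(CC)CC)=C(C(C)C)C(=C)[C@@]1(C)O[Si](CC)(CC)CC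
F6 | step 17 | 3,11,12-tris-O-triethylsilyl brassicicene M | COC[C@@]1(O[Si](CC)(CC)CC)CC[C@@H]2/C1=C\[C@@]1(O[Si](CC)(CC)CC)C(=O)C(C(C)C)=C(C[C@H](O)[C@@H]2C)[C@@]1(C)O[Si](CC)(CC)CC
F7 | step 19 | C8 ketone of 33 | COC[C@@]1(B3OC(C)(C)C(C)(C)O3)CC[C@@H]2/C1=C\[C@@]1(O[Si](CC)(CC)CC)C(=O)C(C(C)C)=C(CC(=O)[C@@H]2C)[C@@]1(C)O[Si](CC)(CC)CC
F8 | step 11 | racemic 5-hydroxy-3-isopropyl-4,5-dimethylcyclopent-3-ene-1,2-dione | CC(C)C1=C(C)C(C)(O)C(=O)C1=O
F9 | step 11 | ring C (1R,5S) diastereomer of 23 | CS(=O)(=O)OC[C@@H]([C@@H](C)C#N)C#C[C@]1(O)C(=O)C(C(C)C)=C(C)[C@]1(C)O
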